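Readings and results stem from a simulated flask for an exercise; the scatter is artificial.

At 5.00 min gamma holds twice the product of epsilon, although it was charged with 2.62 times the nucleophile, so the yield grows less than in proportion to the charge, and I want one reckoning that covers both runs.

| flask | electrophile | nucleophile | gas | remark | time |
|---|---|---|---|---|---|
| epsilon | 20 mM | 1.6 equiv | 0.84 mM (held) | run made earlier |  |
| gamma | 20 mM | 4.2 equiv | 0.84 mM (held) | run made earlier |  |
| grey | 20 mM | 2.70 equiv | 0.84 mM (held) |  | 10 min |
| blue | 20 mM | 1.80 equiv | 0.84 mM (held) |  | 10 min |
| violet | 20 mM | 4.00 equiv | 0.84 mM (held) |  | 10 min |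

| run | time / min | electrophile / % | product / % |
|---|---|---|---|
| epsilon | 0.417 | 97.2 | 4.3 |
| epsilon | 1.00 | 90.8 | 9.4 |
| epsilon | 2.00 | 82.4 | 15.3 |
| epsilon | 5.00 | 68.1 | 33.5 |
| gamma | 1.33 | 70.8 | 29.2 |
| gamma | 2.50 | 56.1 | 45.2 |
| gamma | 4.00 | 40.3 | 58.6 |
| gamma | 5.00 | 35.5 | 66.2 |

(readings scatter by 1 percentage point)

* part of the electrophile that has reacted at the end, grey
* part of the electrophile that has reacted at the end, blue
* part of the electrophile that has reacted at the end, violet
* what raising the equivalents of nucleophile from its lowest to its highest value here does to the part of the electrophile that has reacted (changes below 5 percentage points count as none) (no change / it rises / it falls)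

- at the start none of free base is dissolved
- steps that have been proposed: electrophile + nucleophile -> acid set free + product; acid set free + free base <-> salt of the base; nucleophile + acid set free <-> protonated nucleophile; 2 free base -> homo dimer; gas <-> free base

I count in fractions of the charge: f is the part of the electrophile that has reacted and e the equivalents of nucleophile. At the start the rate df/dt is κe, with κ the second-order constant times the electrophile charge. Each turnover then sets free one acid, and the gas, which saturates at 4.20% of the electrophile charge, offers less free base at any moment than the nucleophile charged even in epsilon, so I let the nucleophile take the acid. That costs two nucleophiles per turnover, and later the rate is κ(1 − f)(e − 2f). In blue this makes the nucleophile the limiting reagent, its charge covering 90.0% of the electrophile.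

Integrating joins the two ends: ln[(e − 2f)/(e(1 − f))] = (e − 2)κt. I take f at 5.00 min as the mean of product formed and electrophile lost, which is 32.7% for epsilon and 65.3% for gamma. Epsilon then reads κ as 0.0648 min⁻¹ and gamma as 0.0625 min⁻¹. Their mean I call the clock, the fraction of the electrophile that one equivalent of free nucleophile turns per minute at full electrophile: 0.0636 min⁻¹.

Solving for f at 10 min, I get 68.4% for grey, 51.8% for blue and 83.7% for violet, so violet ends higher than blue by 32 percentage points.

The forecast, holding that “each turnover removes two nucleophiles”, says 68% for grey, 52% for blue and 83% for violet, and of the trend that it rises. Grey, blue and violet give 68.9%, 52.2% and 84.2%, and on going from the lowest charge of nucleophile, in blue, to the highest, in violet, the part reacted does this: it rises, by 32 points.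

    electrophile + nucleophile → acid set free + product (k = 0.0540 L mol⁻¹ s⁻¹)
    acid set free + free base ⇌ salt of the base (K = 1700 L mol⁻¹, k = 1.20 L mol⁻¹ s⁻¹)
    nucleophile + acid set free ⇌ protonated nucleophile, settled at all times (K = 1.70 × 10⁵ L mol⁻¹)
    2 free base → homo dimer (k = 0.650 L mol⁻¹ s⁻¹)
    gas ⇌ free base, rate k5*(csat - [free base]) (kL = 0.0780 s⁻¹)

Now the neighbour of violet, charged with 2.40 equiv of nucleophile, its other charges and the time held. The same clock and the same cost give 63.5% reacted, and that flask gives 64.0%. Two nucleophiles per turnover then leave 47.1% of its nucleophile charge free, and the neighbour holds 47% of that charge unbound at the end.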